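## Retrosynthetic overview

1. Cut the ester C–O bond: target ⇐ spiro-epoxy lactone 22 (left half, acid held as tert-butyl ester) + dihydroxy acid 28 (right half); the carboxylate opens the epoxide at CH2 and gives the primary ester and the tertiary alcohol in one step.
2. 22 ⇐ seco hydroxy acid 21 (seven-ring lactonisation) ⇐ oxidative C–C cleavage of ring A of cis-octalin 15 after a Schenck ene transposition; the spiro-epoxide comes from the ring B ketone.
3. Key step: Diels–Alder reaction of (S)-cryptone 6 with silyloxy diene 13 builds ring A on ring B and sets both ring-fusion centres from the isopropyl centre.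
4. 28 ⇐ 6 by anti conjugate vinylation/enol triflate, Stille hydroxymethylation and cross-metathesis; 6 ⇐ (+)-limonene oxide, the only source of chirality.
5. Ring order: ring B is bought; ring A is made by cycloaddition, then opened and re-closed as the seven-membered lactone; the right-half cyclohexene is ring B of a second molecule of 6.

Assumption: commercial (+)-limonene oxide ((4R), cis/trans mixture) is used as such, because the epoxide stereocentres are erased in steps 3–4.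

## Route

Step 1
Reactants: 1 (+)-limonene oxide
Product: 2 (4R)-1-methyl-4-(propan-2-yl)-7-oxabicyclo[4.1.0]heptane
Conditions: H2 (1 atm), RhCl(PPh3)3 (2 mol %), PhH/EtOH, rt
Reagents that add atoms: none
Why: Homogeneous hydrogenation reduces the 1,1-disubstituted isopropenyl alkene only and leaves the epoxide and the C4 stereocentre untouched.

Step 2
Reactants: 2 dihydrolimonene oxide
Product: 3 (5R)-2-methylidene-5-(propan-2-yl)cyclohexan-1-ol
Conditions: LiN(iPr)2 (2.5 equiv), Et2O, 0 °C to reflux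
Reagents that add atoms: none
Why: Base-promoted epoxide-to-allylic-alcohol isomerisation (syn β-elimination) takes a proton from the unhindered methyl group and gives the exocyclic methylene alcohol.

Step 3
Reactants: 3 exocyclic allylic alcohol
Product: 4 (4R)-2-hydroxy-4-(propan-2-yl)cyclohexan-1-one
Conditions: O3, CH2Cl2/MeOH, −78 °C; then Me2S, −78 °C to rt
Reagents that add atoms: ozone, [O-][O+]=O
Why: Ozonolysis with reductive work-up removes the exocyclic CH2 and leaves the ring ketone.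

Step 4
Reactants: 4 α-hydroxy ketone
Product: 6 (4S)-4-(propan-2-yl)cyclohex-2-en-1-one [(S)-cryptone], via α-mesyloxy ketone 5 (not isolated)
Conditions: MsCl, Et3N, CH2Cl2, 0 °C; then DBU, PhMe, 60 °C
Reagents that add atoms: none
Why: Sulfonylation followed by E2 elimination of the α-mesylate with the C3 hydrogen gives the conjugated enone; the γ stereocentre is not touched (the descriptor changes only through CIP priorities).

Step 5
Reactants: 7 tert-butyl 2-bromopropanoate; 8 triethyl phosphite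
Product: 9 tert-butyl 2-(diethoxyphosphoryl)propanoate
Conditions: neat, 140 °C, EtBr distilled off
Reagents that add atoms: none
Why: Michaelis–Arbuzov reaction of the α-bromo ester.

Step 6
Reactants: 9 phosphonate; 10 2,2-dimethoxyacetaldehyde
Product: 12 tert-butyl (2E)-2-methyl-4-oxobut-2-enoate, via dimethyl acetal 11 (not isolated)
Conditions: LiCl, DBU, MeCN, 0 °C to rt; then 1 M aq HCl, THF, rt
Reagents that add atoms: water, O
Why: Horner–Wadsworth–Emmons olefination (Masamune–Roush conditions) followed by mild acetal hydrolysis that spares the tert-butyl ester; the alkene geometry is irrelevant because this bond becomes the diene single bond.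

Step 7
Reactants: 12 enal ester
Product: 13 tert-butyl (3E)-4-[(tert-butyldimethylsilyl)oxy]-2-methylidenebut-3-enoate
Conditions: TBSOTf, Et3N, Et2O, 0 °C; used at once
Reagents that add atoms: tert-butyldimethylsilyl trifluoromethanesulfonate, CC(C)(C)[Si](C)(C)OS(=O)(=O)C(F)(F)F
Why: Soft γ-enolisation (O-silylation, loss of a methyl proton) gives the (E)-1-silyloxy diene.

Step 8
Reactants: 6 (S)-cryptone; 13 silyloxy diene
Product: 14 tert-butyl (4S,4aR,8S,8aS)-4-[(tert-butyldimethylsilyl)oxy]-5-oxo-8-(propan-2-yl)-1,4,4a,5,6,7,8,8a-octahydronaphthalene-2-carboxylate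
Conditions: Me2AlCl (0.3 equiv), CH2Cl2, −78 to −20 °C, 13 added slowly
Reagents that add atoms: none
Why: Lewis-acid-catalysed Diels–Alder reaction; the silyloxy terminus bonds to the enone α-carbon and the CH2 terminus to the β-carbon (ortho and para effects reinforce), the diene adds endo and suprafacially to the face anti to the isopropyl group, so ring A is cis-fused and both ring-fusion centres follow from the bought centre (the C4 carbinol centre is lost later).

Step 9
Reactants: 14 cis-octalone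
Product: 15 tert-butyl (4S,4aR,5R,8S,8aS)-4-[(tert-butyldimethylsilyl)oxy]-8-(propan-2-yl)-1,4,4a,6,7,8,8a-heptahydrospiro[naphthalene-5,2'-oxirane]-2-carboxylate
Conditions: Me3S+ I−, n-BuLi, THF, −10 °C; then 14, −78 to 0 °C
Reagents that add atoms: trimethylsulfonium iodide, C[S+](C)C.[I-]
Why: Corey–Chaykovsky epoxidation; the sulfonium ylide attacks the ketone irreversibly along the axial trajectory on the convex face, anti to the axial ring A bond at C4a, which places CH2 axial and O equatorial (5R) and removes the ketone before C4a can epimerise.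

Step 10
Reactants: 15 spiro-epoxide enoate
Product: 18 tert-butyl (4R,4aR,5R,8S,8aR)-3,4-dihydroxy-8-(propan-2-yl)-3,4,4a,6,7,8,8a-heptahydrospiro[naphthalene-5,2'-oxirane]-2-carboxylate (C3 epimers), via allylic hydroperoxide 16 (not isolated), via silyl ether alcohol 17 (not isolated)
Conditions: O2, hν (Na lamp), tetraphenylporphyrin (cat.), CH2Cl2, 0 °C; then PPh3; then Bu4NF, THF, 0 °C
Reagents that add atoms: dioxygen, O=O
Why: Schenck ene reaction of singlet oxygen with the α,β-unsaturated ester abstracts hydrogen from the ring CH2 geminal to the ester (gem effect), moving the alkene to C1=C2 and placing oxygen on C3; phosphine reduces the hydroperoxide and fluoride removes the silyl group (the C3/C4 carbinol centres are destroyed in step 11).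

Step 11
Reactants: 18 diol
Product: 19 tert-butyl (2E)-2-formyl-3-[(3R,4S,5R,6S)-4-formyl-6-(propan-2-yl)-1-oxaspiro[2.5]octan-5-yl]prop-2-enoate
Conditions: NaIO4, THF/H2O (pH 7), 0 °C to rt
Reagents that add atoms: none
Why: Periodate glycol cleavage opens ring A between the two carbinol carbons; the ring alkene geometry (formyl cis to the ring carbon) is carried over unchanged.

Step 12
Reactants: 19 dialdehyde
Product: 20 tert-butyl (2E)-3-[(3R,4S,5R,6S)-4-formyl-6-(propan-2-yl)-1-oxaspiro[2.5]octan-5-yl]-2-(hydroxymethyl)prop-2-enoate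
Conditions: NaBH4 (0.3 equiv), CeCl3·7H2O, MeOH, −78 °C
Reagents that add atoms: none
Why: Luche reduction is selective for the conjugated, unhindered aldehyde (1,2-addition) over the hindered saturated aldehyde, which is masked as its hemiacetal under these conditions.

Step 13
Reactants: 20 hydroxy aldehyde
Product: 21 (3R,4S,5R,6S)-5-[(1E)-3-tert-butoxy-2-(hydroxymethyl)-3-oxoprop-1-en-1-yl]-6-(propan-2-yl)-1-oxaspiro[2.5]octane-4-carboxylic acid
Conditions: NaClO2, NaH2PO4, 2-methylbut-2-ene, t-BuOH/H2O, 0 °C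
Reagents that add atoms: sodium chlorite, [Na+].[O-]Cl=O
Why: Pinnick oxidation converts the aldehyde to the acid at pH about 4 without touching the allylic alcohol, the epoxide or the α-stereocentre.

Step 14
Reactants: 21 hydroxy acid
Product: 22 tert-butyl (5aR,6S,9R,9aS)-1-oxo-6-(propan-2-yl)-1,5a,6,7,8,9a-hexahydro-3H-spiro[2-benzoxepine-9,2'-oxirane]-4-carboxylate
Conditions: 2-methyl-6-nitrobenzoic anhydride, DMAP, Et3N, CH2Cl2 (2 mM), rt
Reagents that add atoms: none
Why: Shiina lactonisation; acyl activation lets the primary allylic alcohol close only the seven-membered ring, which is pre-organised by the cis ring substituents and the in-ring alkene geometry.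

Step 15
Reactants: 6 (S)-cryptone
Product: 24 (3S,4S)-3-ethenyl-4-(propan-2-yl)cyclohex-1-en-1-yl trifluoromethanesulfonate, via bromomagnesium enolate 23 (not isolated)
Conditions: CH2=CHMgBr, CuBr·SMe2 (10 mol %), THF, −78 to −40 °C; then PhNTf2, DMPU, −78 °C to rt
Reagents that add atoms: vinylmagnesium bromide, C=C[Mg]Br; N-phenylbis(trifluoromethanesulfonimide), O=S(=O)(N(c1ccccc1)S(=O)(=O)C(F)(F)F)C(F)(F)F
Why: Copper-catalysed conjugate addition delivers the vinyl group anti to the adjacent isopropyl group (trans-3,4), and O-triflation of the regiodefined enolate fixes the ring alkene position.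

Step 16
Reactants: 24 enol triflate
Product: 25 [(3S,4S)-3-ethenyl-4-(propan-2-yl)cyclohex-1-en-1-yl]methanol
Conditions: Bu3SnCH2OH, Pd(PPh3)4 (5 mol %), LiCl, dioxane, 95 °C
Reagents that add atoms: (tributylstannyl)methanol, CCCC[Sn](CCCC)(CCCC)CO
Why: Stille cross-coupling of the enol triflate installs the hydroxymethyl carbon with retention of the alkene position; no stereocentre is involved.

Step 17
Reactants: 25 dienyl alcohol; 26 methyl 2-(hydroxymethyl)prop-2-enoate (5 equiv)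
Product: 27 methyl (2E)-2-(hydroxymethyl)-3-[(1S,6S)-3-(hydroxymethyl)-6-(propan-2-yl)cyclohex-2-en-1-yl]prop-2-enoate
Conditions: second-generation Hoveyda–Grubbs catalyst RuCl2(H2IMes)(=CH-C6H4-2-OiPr) (7 mol %), CH2Cl2, 40 °C
Reagents that add atoms: none
Why: Olefin cross-metathesis of the terminal vinyl group with the 1,1-disubstituted acrylate gives the trisubstituted enoate with the ester trans to the ring (E, thermodynamic); the trisubstituted ring alkene does not react.

Step 18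
Reactants: 27 methyl ester
Product: 28 (2E)-2-(hydroxymethyl)-3-[(1S,6S)-3-(hydroxymethyl)-6-(propan-2-yl)cyclohex-2-en-1-yl]prop-2-enoic acid
Conditions: LiOH, THF/H2O, rt; then 1 M HCl to pH 3
Reagents that add atoms: lithium hydroxide, [Li+].[OH-]
Why: Saponification of the only ester present.

Step 19
Reactants: 22 spiro-epoxy lactone; 28 acid (1.5 equiv)
Product: 29 tert-butyl (5aR,6S,9R,9aS)-9-hydroxy-9-({[(2E)-2-(hydroxymethyl)-3-[(1S,6S)-3-(hydroxymethyl)-6-(propan-2-yl)cyclohex-2-en-1-yl]prop-2-enoyl]oxy}methyl)-1-oxo-6-(propan-2-yl)-1,3,5a,6,7,8,9,9a-octahydro-2-benzoxepine-4-carboxylate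
Conditions: Cs2CO3 (0.3 equiv), DMF, 60 °C
Reagents that add atoms: none
Why: SN2 opening of the 1,1-disubstituted epoxide at CH2 by the cesium carboxylate forms the primary ester and frees the tertiary alcohol with its configuration retained; the excess acid keeps the medium buffered so the lactone survives.

Step 20
Reactants: 29 tert-butyl ester
Product: 30 target acid
Conditions: CF3CO2H/CH2Cl2 (1:5), 0 °C
Reagents that add atoms: none
Why: Acidolysis of the tert-butyl ester (loss of isobutene) frees the acid; the lactone and the linking ester are stable and the tertiary alcohol is deactivated by its β-acyloxy groups.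

## Compound list

1 | (4R)-1-methyl-4-(prop-1-en-2-yl)-7-oxabicyclo[4.1.0]heptane, (+)-limonene oxide, cis/trans mixture | CC(=C)[C@@H]1CCC2(C)OC2C1 | starting material
2 | (4R)-1-methyl-4-(propan-2-yl)-7-oxabicyclo[4.1.0]heptane, epoxide diastereomers | CC(C)[C@@H]1CCC2(C)OC2C1 | intermediate
3 | (5R)-2-methylidene-5-(propan-2-yl)cyclohexan-1-ol, C1 epimers | CC(C)[C@@H]1CCC(=C)C(O)C1 | intermediate
4 | (4R)-2-hydroxy-4-(propan-2-yl)cyclohexan-1-one, C2 epimers | CC(C)[C@@H]1CCC(=O)C(O)C1 | intermediate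
5 | (5R)-2-oxo-5-(propan-2-yl)cyclohexyl methanesulfonate, C1 epimers | CC(C)[C@@H]1CCC(=O)C(OS(C)(=O)=O)C1 | intermediate
6 | (4S)-4-(propan-2-yl)cyclohex-2-en-1-one, (S)-cryptone | CC(C)[C@@H]1CCC(=O)C=C1 | intermediate
7 | tert-butyl 2-bromopropanoate, racemic | CC(Br)C(=O)OC(C)(C)C | starting material
8 | triethyl phosphite | CCOP(OCC)OCC | starting material
9 | tert-butyl 2-(diethoxyphosphoryl)propanoate, racemic | CCOP(=O)(OCC)C(C)C(=O)OC(C)(C)C | intermediate
10 | 2,2-dimethoxyacetaldehyde | COC(OC)C=O | starting material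
11 | tert-butyl (2E)-4,4-dimethoxy-2-methylbut-2-enoate | COC(OC)/C=C(\C)C(=O)OC(C)(C)C | intermediate
12 | tert-butyl (2E)-2-methyl-4-oxobut-2-enoate | O=C/C=C(\C)C(=O)OC(C)(C)C | intermediate
13 | tert-butyl (3E)-4-[(tert-butyldimethylsilyl)oxy]-2-methylidenebut-3-enoate | C=C(/C=C/O[Si](C)(C)C(C)(C)C)C(=O)OC(C)(C)C | intermediate
14 | tert-butyl (4S,4aR,8S,8aS)-4-[(tert-butyldimethylsilyl)oxy]-5-oxo-8-(propan-2-yl)-1,4,4a,5,6,7,8,8a-octahydronaphthalene-2-carboxylate, cis-fused | CC(C)[C@@H]1CCC(=O)[C@H]2[C@@H](O[Si](C)(C)C(C)(C)C)C=C(C(=O)OC(C)(C)C)C[C@@H]12 | intermediate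
15 | tert-butyl (4S,4aR,5R,8S,8aS)-4-[(tert-butyldimethylsilyl)oxy]-8-(propan-2-yl)-1,4,4a,6,7,8,8a-heptahydrospiro[naphthalene-5,2'-oxirane]-2-carboxylate | CC(C)[C@@H]1CC[C@]2(CO2)[C@H]3[C@@H](O[Si](C)(C)C(C)(C)C)C=C(C(=O)OC(C)(C)C)C[C@@H]13 | intermediate
16 | tert-butyl (4R,4aR,5R,8S,8aR)-4-[(tert-butyldimethylsilyl)oxy]-3-hydroperoxy-8-(propan-2-yl)-3,4,4a,6,7,8,8a-heptahydrospiro[naphthalene-5,2'-oxirane]-2-carboxylate, C3 epimers | CC(C)[C@@H]1CC[C@]2(CO2)[C@H]3[C@@H](O[Si](C)(C)C(C)(C)C)C(OO)C(C(=O)OC(C)(C)C)=C[C@@H]13 | intermediate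
17 | tert-butyl (4R,4aR,5R,8S,8aR)-4-[(tert-butyldimethylsilyl)oxy]-3-hydroxy-8-(propan-2-yl)-3,4,4a,6,7,8,8a-heptahydrospiro[naphthalene-5,2'-oxirane]-2-carboxylate, C3 epimers | CC(C)[C@@H]1CC[C@]2(CO2)[C@H]3[C@@H](O[Si](C)(C)C(C)(C)C)C(O)C(C(=O)OC(C)(C)C)=C[C@@H]13 | intermediate
18 | tert-butyl (4R,4aR,5R,8S,8aR)-3,4-dihydroxy-8-(propan-2-yl)-3,4,4a,6,7,8,8a-heptahydrospiro[naphthalene-5,2'-oxirane]-2-carboxylate, C3 epimers | CC(C)[C@@H]1CC[C@]2(CO2)[C@H]3[C@@H](O)C(O)C(C(=O)OC(C)(C)C)=C[C@@H]13 | intermediate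
19 | tert-butyl (2E)-2-formyl-3-[(3R,4S,5R,6S)-4-formyl-6-(propan-2-yl)-1-oxaspiro[2.5]octan-5-yl]prop-2-enoate | CC(C)[C@@H]1CC[C@]2(CO2)[C@@H](C=O)[C@H]1/C=C(\C=O)C(=O)OC(C)(C)C | intermediate
20 | tert-butyl (2E)-3-[(3R,4S,5R,6S)-4-formyl-6-(propan-2-yl)-1-oxaspiro[2.5]octan-5-yl]-2-(hydroxymethyl)prop-2-enoate | CC(C)[C@@H]1CC[C@]2(CO2)[C@@H](C=O)[C@H]1/C=C(\CO)C(=O)OC(C)(C)C | intermediate
21 | (3R,4S,5R,6S)-5-[(1E)-3-tert-butoxy-2-(hydroxymethyl)-3-oxoprop-1-en-1-yl]-6-(propan-2-yl)-1-oxaspiro[2.5]octane-4-carboxylic acid | CC(C)[C@@H]1CC[C@]2(CO2)[C@@H](C(=O)O)[C@H]1/C=C(\CO)C(=O)OC(C)(C)C | intermediate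
22 | tert-butyl (5aR,6S,9R,9aS)-1-oxo-6-(propan-2-yl)-1,5a,6,7,8,9a-hexahydro-3H-spiro[2-benzoxepine-9,2'-oxirane]-4-carboxylate | CC(C)[C@@H]1CC[C@]2(CO2)[C@H]3C(=O)OCC(C(=O)OC(C)(C)C)=C[C@@H]13 | intermediate
23 | bromomagnesium (3S,4S)-3-ethenyl-4-(propan-2-yl)cyclohex-1-en-1-olate | C=C[C@@H]1C=C(O[Mg]Br)CC[C@H]1C(C)C | intermediate
24 | (3S,4S)-3-ethenyl-4-(propan-2-yl)cyclohex-1-en-1-yl trifluoromethanesulfonate | C=C[C@@H]1C=C(OS(=O)(=O)C(F)(F)F)CC[C@H]1C(C)C | intermediate
25 | [(3S,4S)-3-ethenyl-4-(propan-2-yl)cyclohex-1-en-1-yl]methanol | C=C[C@@H]1C=C(CO)CC[C@H]1C(C)C | intermediate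
26 | methyl 2-(hydroxymethyl)prop-2-enoate | COC(=O)C(=C)CO | starting material
27 | methyl (2E)-2-(hydroxymethyl)-3-[(1S,6S)-3-(hydroxymethyl)-6-(propan-2-yl)cyclohex-2-en-1-yl]prop-2-enoate | COC(=O)/C(=C/[C@@H]1C=C(CO)CC[C@H]1C(C)C)CO | intermediate
28 | (2E)-2-(hydroxymethyl)-3-[(1S,6S)-3-(hydroxymethyl)-6-(propan-2-yl)cyclohex-2-en-1-yl]prop-2-enoic acid | OC(=O)/C(=C/[C@@H]1C=C(CO)CC[C@H]1C(C)C)CO | intermediate
29 | tert-butyl (5aR,6S,9R,9aS)-9-hydroxy-9-({[(2E)-2-(hydroxymethyl)-3-[(1S,6S)-3-(hydroxymethyl)-6-(propan-2-yl)cyclohex-2-en-1-yl]prop-2-enoyl]oxy}methyl)-1-oxo-6-(propan-2-yl)-1,3,5a,6,7,8,9,9a-octahydro-2-benzoxepine-4-carboxylate | CC(C)[C@@H]1CC[C@](O)(COC(=O)/C(=C/[C@@H]2C=C(CO)CC[C@H]2C(C)C)CO)[C@H]2C(=O)OCC(C(=O)OC(C)(C)C)=C[C@@H]12 | intermediate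
30 | (5aR,6S,9R,9aS)-9-hydroxy-9-({[(2E)-2-(hydroxymethyl)-3-[(1S,6S)-3-(hydroxymethyl)-6-(propan-2-yl)cyclohex-2-en-1-yl]prop-2-enoyl]oxy}methyl)-1-oxo-6-(propan-2-yl)-1,3,5a,6,7,8,9,9a-octahydro-2-benzoxepine-4-carboxylic acid | CC(C)[C@@H]1CC[C@](O)(COC(=O)/C(=C/[C@@H]2C=C(CO)CC[C@H]2C(C)C)CO)[C@H]2C(=O)OCC(C(=O)O)=C[C@@H]12 | target

## Step count and risks

Total steps: 20. Longest linear sequence: 13 (steps 1–4, 8–14, 19, 20).

Most likely to fail, step 8: diene 13 carries its own acrylate and can dimerise faster than it adds to the sluggish enone 6. The fallback sets out from 6 and comes back at 15. Sodium formylacetone is O-silylated with TBSCl to (3E)-4-[(tert-butyldimethylsilyl)oxy]but-3-en-2-one F1, which Me3SiOTf/Et3N converts into the ester-free diene tert-butyl(dimethyl){[(1E)-3-[(trimethylsilyl)oxy]buta-1,3-dien-1-yl]oxy}silane F2. Its cycloaddition with 6 (PhMe, 110 °C, or ZnCl2 cat.) gives the cis-fused silyl enol ether (4S,4aR,8S,8aS)-4-[(tert-butyldimethylsilyl)oxy]-8-(propan-2-yl)-2-[(trimethylsilyl)oxy]-4,4a,6,7,8,8a-hexahydronaphthalen-5(1H)-one F3 (numbered as 14). Me3S+ I−/n-BuLi gives its spiro-epoxide F4, CsF/PhNTf2 turns the trimethylsilyl enol ether regiospecifically into the enol triflate F5, and Pd(OAc)2/Xantphos, CO, t-BuOH, Et3N carbonylation installs the tert-butyl ester, which is 15.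

Second, step 10: the ene reaction of an ester-deactivated, γ-oxygenated alkene may be too slow or unselective. The fallback sets out from 15 and comes back at 17 (then Bu4NF as in step 10 gives 18). LiOOt-Bu epoxidises the enoate to the glycidic ester F6, SmI2 (THF, HMPA) opens it reductively at the α-carbon to the β-hydroxy ester F7 without touching the spiro-epoxide, LiN(iPr)2 (2.2 equiv) then PhSeBr gives the α-phenylselanyl β-hydroxy ester F8, and H2O2 triggers selenoxide syn-elimination away from the carbinol carbon to give 17.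

Third, step 17: cross-metathesis next to a hindered allylic stereocentre to form a trisubstituted enoate may stall. The fallback sets out from 24 and comes back at 27. Ozonolysis of the vinyl group of 24 (O3, CH2Cl2/MeOH, −78 °C, Me2S; the enol triflate alkene is deactivated) gives (1S,6S)-6-(propan-2-yl)-3-{[(trifluoromethyl)sulfonyl]oxy}cyclohex-2-ene-1-carbaldehyde F9. Tandem oxa-Michael/Horner–Wadsworth–Emmons reaction with trimethyl 2-phosphonoacrylate and 4-MeOC6H4CH2ONa gives the (E)-2-[(4-methoxybenzyl)oxymethyl] enoate triflate F10, Stille hydroxymethylation as in step 16 gives the allylic alcohol F11, and DDQ (CH2Cl2, pH 7 buffer, 0 °C) removes the 4-methoxybenzyl group to give 27.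

Further compounds
F1 | step 8 | (3E)-4-[(tert-butyldimethylsilyl)oxy]but-3-en-2-one | CC(=O)/C=C/O[Si](C)(C)C(C)(C)C
F2 | step 8 | tert-butyl(dimethyl){[(1E)-3-[(trimethylsilyl)oxy]buta-1,3-dien-1-yl]oxy}silane | C=C(O[Si](C)(C)C)/C=C/O[Si](C)(C)C(C)(C)C
F3 | step 8 | (4S,4aR,8S,8aS)-4-[(tert-butyldimethylsilyl)oxy]-8-(propan-2-yl)-2-[(trimethylsilyl)oxy]-4,4a,6,7,8,8a-hexahydronaphthalen-5(1H)-one | CC(C)[C@@H]1CCC(=O)[C@H]2[C@@H](O[Si](C)(C)C(C)(C)C)C=C(O[Si](C)(C)C)C[C@@H]12
F4 | step 8 | (4S,4aR,5R,8S,8aS)-4-[(tert-butyldimethylsilyl)oxy]-8-(propan-2-yl)-2-[(trimethylsilyl)oxy]-1,4,4a,6,7,8,8a-heptahydrospiro[naphthalene-5,2'-oxirane] | CC(C)[C@@H]1CC[C@]2(CO2)[C@H]3[C@@H](O[Si](C)(C)C(C)(C)C)C=C(O[Si](C)(C)C)C[C@@H]13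
F5 | step 8 | (4S,4aR,5R,8S,8aS)-4-[(tert-butyldimethylsilyl)oxy]-8-(propan-2-yl)-1,4,4a,6,7,8,8a-heptahydrospiro[naphthalene-5,2'-oxirane]-2-yl trifluoromethanesulfonate | CC(C)[C@@H]1CC[C@]2(CO2)[C@H]3[C@@H](O[Si](C)(C)C(C)(C)C)C=C(OS(=O)(=O)C(F)(F)F)C[C@@H]13
F6 | step 10 | 2,3-epoxide of 15 (glycidic tert-butyl ester, epoxide diastereomers) | CC(C)[C@@H]1CC[C@]2(CO2)[C@H]3[C@@H](O[Si](C)(C)C(C)(C)C)C4OC4(C(=O)OC(C)(C)C)C[C@@H]13
F7 | step 10 | 3-hydroxy-2,3-dihydro derivative of 15 (β-hydroxy tert-butyl ester, diastereomers at C2 and C3) | CC(C)[C@@H]1CC[C@]2(CO2)[C@H]3[C@@H](O[Si](C)(C)C(C)(C)C)C(O)C(C(=O)OC(C)(C)C)C[C@@H]13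
F8 | step 10 | 2-(phenylselanyl) derivative of F7 | CC(C)[C@@H]1CC[C@]2(CO2)[C@H]3[C@@H](O[Si](C)(C)C(C)(C)C)C(O)C([Se]c4ccccc4)(C(=O)OC(C)(C)C)C[C@@H]13
F9 | step 17 | (1S,6S)-6-(propan-2-yl)-3-{[(trifluoromethyl)sulfonyl]oxy}cyclohex-2-ene-1-carbaldehyde | O=C[C@@H]1C=C(OS(=O)(=O)C(F)(F)F)CC[C@H]1C(C)C
F10 | step 17 | methyl (2E)-2-{[(4-methoxyphenyl)methoxy]methyl}-3-[(1R,6S)-6-(propan-2-yl)-3-{[(trifluoromethyl)sulfonyl]oxy}cyclohex-2-en-1-yl]prop-2-enoate | COC(=O)/C(=C/[C@@H]1C=C(OS(=O)(=O)C(F)(F)F)CC[C@H]1C(C)C)COCc1ccc(OC)cc1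
F11 | step 17 | methyl (2E)-3-[(1S,6S)-3-(hydroxymethyl)-6-(propan-2-yl)cyclohex-2-en-1-yl]-2-{[(4-methoxyphenyl)methoxy]methyl}prop-2-enoate | COC(=O)/C(=C/[C@@H]1C=C(CO)CC[C@H]1C(C)C)COCc1ccc(OC)cc1
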